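Retrosynthesis: the two vanilloyl C(=O)–O bonds at O3 and O4 are cut first. The carboxyl carbon C7 is then tied back to O5 as the 1,5-lactone (6-oxabicyclo[3.2.1]octan-7-one), which masks O5 and CO2H.
Enabling feature: C1 carries OH and CO2H on one carbon between two CH2 groups, the imprint of a benzilic rearrangement, and C7 is cis-1,3 to O5 across the cyclohexane. Cutting C1–C2 and rejoining C2 to C7 puts C7 into the ring and gives a cycloheptane-1,2-dione (ring C1–C7–C2–C3–C4–C5–C6) with O5 as built-in nucleophile.
The dione goes back through the diol to a cycloheptene. This is cut at C1=C7 (ring-closing metathesis) to a nona-1,8-diene, then at C5–C6 (allylation) and at C7=CH2 (Wittig) to 2-deoxy-L-ribose, whose C1–C5 become C7, C2, C3, C4, C5.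
Forward ring order: temporary dioxolane, seven-membered carbocycle, oxygen-bridged hemiketal, cyclohexane plus gamma-lactone in one operation, esters, lactone opening.
Stereochemistry: C3 and C4 come from the sugar, C5 from reagent-controlled allylboration, C1 from the O5–C7 tether during the ring contraction.

Key step: step 9

Remark: the SMILES is read as the 3,4-di-O-vanilloyl ester of the (−)-quinic acid series. Its numbering is used for all intermediates: C1 quaternary carbinol, C7 its carboxyl carbon, C3 and C4 the acylated carbinols, C5 the free carbinol, C2 and C6 the CH2 groups.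

Step 1
Reactants: 1 2-deoxy-L-ribose
Product: 2 2-deoxy-3,4-O-isopropylidene-L-erythro-pentopyranose (anomer mixture)
Conditions: 2-methoxypropene, PPTS (cat.), EtOAc, −10 °C to rt
Reagents that add atoms: 2-methoxypropene, C=C(C)OC
Why: Acid-catalysed acetal exchange with the enol ether under kinetic conditions takes the cis-3,4-diol of the pyranose form into a cis-fused dioxolane and leaves the lactol free, a standard operation on 2-deoxypentoses that touches no stereocentre.

Step 2
Reactants: 2 2-deoxy-3,4-O-isopropylidene-L-erythro-pentopyranose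
Product: 3 [(4S,5R)-5-allyl-2,2-dimethyl-1,3-dioxolan-4-yl]methanol
Conditions: Ph3PCH3Br (2.5 equiv), KOt-Bu (2.4 equiv), THF, 0 °C to reflux
Reagents that add atoms: methyltriphenylphosphonium bromide, C[P+](c1ccccc1)(c1ccccc1)c1ccccc1.[Br-]
Why: Wittig methylenation of the aldehyde in equilibrium with the lactol turns sugar C1 (future C7) into a vinyl carbon and frees the primary alcohol at sugar C5, with excess ylide covering the acidic OH.

Step 3
Reactants: 3 [(4S,5R)-5-allyl-2,2-dimethyl-1,3-dioxolan-4-yl]methanol
Product: 4 (4R,5R)-5-allyl-2,2-dimethyl-1,3-dioxolane-4-carbaldehyde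
Conditions: Dess–Martin periodinane (1.2 equiv), CH2Cl2, 0 °C to rt
Reagents that add atoms: none
Why: Dess–Martin oxidation works under nearly neutral conditions, so the alpha-alkoxy aldehyde should form without epimerisation at C4 and is carried on crude.

Step 4
Reactants: 4 (4R,5R)-5-allyl-2,2-dimethyl-1,3-dioxolane-4-carbaldehyde
Product: 6 (1R)-1-[(4S,5R)-5-allyl-2,2-dimethyl-1,3-dioxolan-4-yl]but-3-en-1-ol, via diisopinocampheylborinate 5 (not isolated)
Conditions: B-allyldiisopinocampheylborane of the (−)-α-pinene series (commercial pentane solution, 1.3 equiv), Et2O, −100 to −78 °C; then 3 N NaOH, 30% H2O2, 0 °C to rt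
Reagents that add atoms: B-allyldiisopinocampheylborane (both Ipc groups from (−)-α-pinene), C=CCB([C@H]1C[C@H]2C[C@@H]([C@@H]1C)C2(C)C)[C@H]1C[C@H]2C[C@@H]([C@@H]1C)C2(C)C
Why: Brown asymmetric allylboration through a closed chair (Zimmerman–Traxler) transition state: the reagent of the (−)-α-pinene series delivers allyl to the Re face of the aldehyde and so sets (5R), syn (threo) to O4, by reagent control over the opposite Felkin–Anh preference of the dioxolane aldehyde, and alkaline H2O2 then frees the alcohol from borinate 5.

Step 5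
Reactants: 6 (1R)-1-[(4S,5R)-5-allyl-2,2-dimethyl-1,3-dioxolan-4-yl]but-3-en-1-ol
Product: 7 tert-butyldimethylsilyl ether of 6 (O5–TBS; (1R)-carbinol carbon, cis-(4R,5R)-dioxolane)
Conditions: TBSOTf (1.3 equiv), 2,6-lutidine (2 equiv), CH2Cl2, −78 to 0 °C
Reagents that add atoms: tert-butyldimethylsilyl triflate, CC(C)(C)[Si](C)(C)OS(=O)(=O)C(F)(F)F
Why: Silylation with the silyl triflate masks O5 through the two oxidation steps and stores it as a fluoride-releasable alkoxide for the key step.

Step 6
Reactants: 7 TBS ether diene
Product: 8 (3aR,4R,8aR)-4-(tert-butyldimethylsilyloxy)-2,2-dimethyl-3a,5,8,8a-tetrahydro-4H-cyclohepta[d][1,3]dioxole (cycloheptene, C1=C7 alkene, O3/O4 cis acetonide, O5–TBS trans to O4)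
Conditions: second-generation Grubbs catalyst (H2IMes)(PCy3)Cl2Ru=CHPh (3 mol %), CH2Cl2 (high dilution), reflux
Reagents that add atoms: none
Why: Ring-closing metathesis of two terminal alkenes held cis on the dioxolane closes the seven-membered carbocycle C1–C7–C2–C3–C4–C5–C6 with loss of ethene, a closure well known for sugar-derived nona-1,8-dienes.

Step 7
Reactants: 8 cycloheptene
Product: 9 C1,C7-cis-diol of 8 (mixture of the two face isomers)
Conditions: OsO4 (2 mol %), NMO (1.5 equiv), acetone/H2O, rt
Reagents that add atoms: N-methylmorpholine N-oxide, C[N+]1([O-])CCOCC1; water, O; osmium tetroxide (oxygen carrier), O=[Os](=O)(=O)=O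
Why: Upjohn syn-dihydroxylation of the only alkene; the two new carbinol centres are erased in step 8, so the facial selectivity is of no consequence.

Step 8
Reactants: 9 cis-diol
Product: 10 (3aR,4R,8aR)-4-(tert-butyldimethylsilyloxy)-2,2-dimethyltetrahydro-cyclohepta[d][1,3]dioxole-6,7-dione (cycloheptane-1,2-dione, C1=O and C7=O)
Conditions: 2-iodoxybenzoic acid (4 equiv), DMSO, rt
Reagents that add atoms: none
Why: 2-Iodoxybenzoic acid oxidises vicinal diols to 1,2-diketones without glycol cleavage and without base, which should spare the beta-oxygenated dione from elimination, and it leaves TBS ethers and acetonides alone.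

Step 9
Reactants: 10 O5-TBS cycloheptane-1,2-dione
Product: 13 3,4-O-isopropylidene-1,5-quinide, via hydroxy dione 11 (not isolated), via bridged hemiketal 12 (not isolated)
Conditions: TBAF (1.1 equiv), THF, −20 °C to rt; then AcOH (1.1 equiv)
Reagents that add atoms: none
Why: Proposed new method: fluoride frees the C5 alkoxide of 11, which adds across the ring to C7, the farther carbonyl of the 1,2-dione, and the oxyanion of the resulting hemiketal 12 pushes the C2 methylene from C7 onto the adjacent ketone carbon C1, so that C7 leaves the carbocycle as the lactone carbonyl and the seven-membered ring shrinks to the cyclohexane. The closest known reaction types are the benzilic ester rearrangement of cyclic 1,2-diones with an external alkoxide (cycloheptane-1,2-dione to 1-hydroxycyclohexanecarboxylate) and the base-induced alpha-ketol shift of bridged bicyclic ketols; what has no close precedent is a ring hydroxyl serving as the alkoxide, acting transannularly on an enolisable, beta-oxygenated dione to give the bridged lactone directly. Ring closures: the tetrahydrofuran ring O5–C5–C6–C1–C7 forms by 5-exo-trig addition (attack on C1 would be a 4-exo closure to an oxetane) and survives as the gamma-lactone, while the cyclohexane closes through the suprafacial 1,2-shift that makes the C1–C2 bond. The one new stereocentre, C1, is controlled by the oxygen bridge: C7 stays bonded to O5, so C7 and O5 must be cis on the new ring, C2 can reach only the ketone face under the three-carbon bridge, and the C1 hydroxyl falls on the face of O3 and O4. The step needs O5 and not O3 or O4 as nucleophile, which the acetonide secures, and shift rather than beta-elimination, which the hemiketal secures because C7 is no longer a carbonyl beta to O3 and loss of O5 from the C1 enolate would be a retro-5-endo-trig opening. Conversion of a ketone plus hemiketal into a lactone plus tertiary alkoxide supplies the driving force and makes the shift irreversible.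

Step 10
Reactants: 13 3,4-O-isopropylidene-1,5-quinide
Product: 14 1,5-quinide (quinic acid gamma-lactone; free OH at C1, C3, C4)
Conditions: TFA/H2O (9:1), 0 °C to rt
Reagents that add atoms: none
Why: Acid hydrolysis of the isopropylidene acetal frees the cis-3,4-diol while the bridged gamma-lactone, which itself forms under acid, stays closed.

Step 11
Reactants: 14 1,5-quinide; 15 4-acetoxy-3-methoxybenzoic acid (O-acetylvanillic acid, 2.3 equiv)
Product: 17 3,4-bis-O-(4-acetoxy-3-methoxybenzoyl)-1,5-quinide, via 4-acetoxy-3-methoxybenzoyl chloride 16 (not isolated)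
Conditions: 15, (COCl)2, DMF (cat.), CH2Cl2, 0 °C to rt, concentrate; then 14, pyridine, DMAP (cat.), CH2Cl2, 0 °C to rt
Reagents that add atoms: none
Why: DMAP-catalysed acylation with the acid chloride made in the flask esterifies the two secondary hydroxyls (equatorial O3 first, then axial O4) ahead of the tertiary bridgehead alpha-hydroxy-lactone OH at C1, while the lactone keeps O5 and the carboxyl out of play.

Step 12
Reactants: 17 3,4-bis-O-(4-acetoxy-3-methoxybenzoyl)-1,5-quinide
Product: 18 burkinabin A (3,4-di-O-vanilloylquinic acid)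
Conditions: 2 N aq. HCl/THF (1:1), rt, several days; freeze-drying
Reagents that add atoms: water, O
Why: Acid-catalysed hydrolysis opens the strained gamma-lactone and cleaves the two phenolic acetates far faster than the hindered, electron-rich secondary vanillates, and the acidic medium holds back acyl migration to the freed O5, as is usual in the last step of acylquinic acid syntheses; no stereocentre is touched.

Compound list
1 | 2-deoxy-L-ribose (2-deoxy-L-erythro-pentose, pyranose form) | OC1C[C@@H](O)[C@@H](O)CO1 | starting material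
2 | 2-deoxy-3,4-O-isopropylidene-L-erythro-pentopyranose (anomer mixture) | OC1C[C@H]2OC(C)(C)O[C@H]2CO1 | intermediate
3 | [(4S,5R)-5-allyl-2,2-dimethyl-1,3-dioxolan-4-yl]methanol | C=CC[C@H]1OC(C)(C)O[C@H]1CO | intermediate
4 | (4R,5R)-5-allyl-2,2-dimethyl-1,3-dioxolane-4-carbaldehyde | C=CC[C@H]1OC(C)(C)O[C@H]1C=O | intermediate
5 | diisopinocampheylborinate of 6 (not isolated) | C=CC[C@H]1OC(C)(C)O[C@H]1[C@@H](CC=C)OB([C@H]1C[C@H]2C[C@@H]([C@@H]1C)C2(C)C)[C@H]1C[C@H]2C[C@@H]([C@@H]1C)C2(C)C | intermediate
6 | (1R)-1-[(4S,5R)-5-allyl-2,2-dimethyl-1,3-dioxolan-4-yl]but-3-en-1-ol | C=CC[C@H]1OC(C)(C)O[C@H]1[C@H](O)CC=C | intermediate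
7 | TBS ether of 6 | C=CC[C@H]1OC(C)(C)O[C@H]1[C@H](O[Si](C)(C)C(C)(C)C)CC=C | intermediate
8 | (3aR,4R,8aR)-4-(TBS-oxy)-2,2-dimethyl-3a,5,8,8a-tetrahydro-4H-cyclohepta[d][1,3]dioxole | CC(C)(C)[Si](C)(C)O[C@@H]1CC=CC[C@H]2OC(C)(C)O[C@@H]12 | intermediate
9 | C1,C7-cis-diol of 8 (both face isomers, new centres left open) | CC(C)(C)[Si](C)(C)O[C@@H]1CC(O)C(O)C[C@H]2OC(C)(C)O[C@@H]12 | intermediate
10 | (3aR,4R,8aR)-4-(TBS-oxy)-2,2-dimethyltetrahydro-cyclohepta[d][1,3]dioxole-6,7-dione | CC(C)(C)[Si](C)(C)O[C@@H]1CC(=O)C(=O)C[C@H]2OC(C)(C)O[C@@H]12 | intermediate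
11 | 5-hydroxy cycloheptane-1,2-dione acetonide (formed as its alkoxide, not isolated) | O[C@@H]1CC(=O)C(=O)C[C@H]2OC(C)(C)O[C@@H]12 | intermediate
12 | 1-hydroxy-8-oxabicyclo[3.2.1]octan-7-one 3,4-acetonide (O5 bridges C5 and C7; formed as its oxyanion, not isolated) | O[C@@]12C[C@H]3OC(C)(C)O[C@H]3[C@@H](CC1=O)O2 | intermediate
13 | 3,4-O-isopropylidene-1,5-quinide | O=C1O[C@@H]2C[C@@]1(O)C[C@H]3OC(C)(C)O[C@@H]23 | intermediate
14 | 1,5-quinide | O=C1O[C@@H]2C[C@@]1(O)C[C@@H](O)[C@H]2O | intermediate
15 | 4-acetoxy-3-methoxybenzoic acid | CC(=O)Oc1ccc(C(=O)O)cc1OC | starting material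
16 | 4-acetoxy-3-methoxybenzoyl chloride (not isolated) | CC(=O)Oc1ccc(C(=O)Cl)cc1OC | intermediate
17 | 3,4-bis-O-(4-acetoxy-3-methoxybenzoyl)-1,5-quinide | O=C1O[C@@H]2C[C@@]1(O)C[C@@H](OC(=O)c1ccc(OC(C)=O)c(OC)c1)[C@H]2OC(=O)c1ccc(OC(C)=O)c(OC)c1 | intermediate
18 | burkinabin A | COc1cc(C(=O)O[C@H]2[C@H](O)C[C@](O)(C(=O)O)C[C@H]2OC(=O)c2ccc(O)c(OC)c2)ccc1O | target

Total step count: 12. Longest linear sequence: 12 steps (1 to 18); 15 enters at step 11.

Steps most likely to fail

Step 9 (Proposed new method). Enolisation of the open dione followed by beta-elimination of O3 or O5, retro-aldol cleavage of the freed beta-alkoxide, or aldol self-condensation may outrun the transannular addition and the shift. The fallback uses known chemistry and sets out from dione 10. The classical intermolecular benzilic acid rearrangement with aqueous Ba(OH)2 in dioxane should give, without control at C1, the C1-epimeric 5-O-TBS-3,4-O-isopropylidenequinic acids F1. TBAF in THF then frees O5 to give the C1-epimeric 3,4-O-isopropylidenequinic acids F2. Heating with catalytic TsOH and 2,2-dimethoxypropane in toluene lactonises only the epimer whose carboxyl is cis to O5, which comes back to the route at 13. The other epimer stays an acid and is washed out with aqueous NaHCO3.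

Step 4. Poor facial selectivity is possible, because the reagent has to override the Felkin–Anh preference of the cis-substituted dioxolane aldehyde (mismatched pairing). The fallback sets out from aldehyde 4 and uses the substrate bias instead of fighting it. Addition of allylmagnesium bromide in Et2O at −78 °C should favour the anti alcohol (1S)-1-[(4S,5R)-5-allyl-2,2-dimethyl-1,3-dioxolan-4-yl]but-3-en-1-ol F3. Mitsunobu inversion with 4-nitrobenzoic acid, PPh3 and DIAD gives the inverted (1R)-4-nitrobenzoate F4. Methanolysis with K2CO3 in MeOH comes back to the route at 6.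

Step 11. Acylation at the tertiary C1 hydroxyl may compete with the slow acylation of the axial O4 once O3 carries its ester, which would erode site selectivity. The fallback sets out from 13, in which C1–OH is the only free hydroxyl. CbzCl, DMAP and pyridine give 1-O-benzyloxycarbonyl-3,4-O-isopropylidene-1,5-quinide F5. Aqueous TFA gives 1-O-benzyloxycarbonyl-1,5-quinide F6. Excess 16 with pyridine and DMAP gives, with no selectivity demand, 1-O-benzyloxycarbonyl-3,4-bis-O-(4-acetoxy-3-methoxybenzoyl)-1,5-quinide F7. Hydrogenolysis (H2, palladium on carbon, EtOAc) removes the carbonate and comes back to the route at 17.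

Further compounds
F1 | step 9 | 5-O-TBS-3,4-O-isopropylidenequinic acid, mixture of C1 epimers | CC(C)(C)[Si](C)(C)O[C@@H]1CC(O)(C(=O)O)C[C@H]2OC(C)(C)O[C@@H]12
F2 | step 9 | 3,4-O-isopropylidenequinic acid, mixture of C1 epimers | O[C@@H]1CC(O)(C(=O)O)C[C@H]2OC(C)(C)O[C@@H]12
F3 | step 4 | (1S)-1-[(4S,5R)-5-allyl-2,2-dimethyl-1,3-dioxolan-4-yl]but-3-en-1-ol | C=CC[C@H]1OC(C)(C)O[C@H]1[C@@H](O)CC=C
F4 | step 4 | (1R)-4-nitrobenzoate of 6 | C=CC[C@H]1OC(C)(C)O[C@H]1[C@H](OC(=O)c1ccc(cc1)[N+](=O)[O-])CC=C
F5 | step 11 | 1-O-benzyloxycarbonyl-3,4-O-isopropylidene-1,5-quinide | O=C1O[C@@H]2C[C@@]1(OC(=O)OCc1ccccc1)C[C@H]3OC(C)(C)O[C@@H]23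
F6 | step 11 | 1-O-benzyloxycarbonyl-1,5-quinide | O=C1O[C@@H]2C[C@@]1(OC(=O)OCc1ccccc1)C[C@@H](O)[C@H]2O
F7 | step 11 | 1-O-benzyloxycarbonyl-3,4-bis-O-(4-acetoxy-3-methoxybenzoyl)-1,5-quinide | O=C1O[C@@H]2C[C@@]1(OC(=O)OCc1ccccc1)C[C@@H](OC(=O)c1ccc(OC(C)=O)c(OC)c1)[C@H]2OC(=O)c1ccc(OC(C)=O)c(OC)c1
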